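**Retrosynthetic overview**

- The pyran ring (O1, C2, C3, C4) is cut at O1–C2 and C4–C4a, which leads back to a 2,4-dihydroxybenzoate and 3-methylbut-2-enal (condensation, then oxa-6π closure). The para-phenol is carried as an allyl ether and unmasked last.
- The strategy rests on ring A (C4a, C5, C6, C7, C8, C8a; chromene numbers are kept for these atoms in all intermediates). It is a fully substituted 2,4-dioxygenated benzoate with the ester on C6, oxygen on C7 and C8a, and the prenyl group on C8, that is, a dehydrogenated 4-carbomethoxycyclohexane-1,3-dione.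
- That dione is cut at C5–C6 and C7–C8 into dimethyl malonate (C6, C7 and the ester) and an E-enone. The enone's ketone carbon becomes C8a, its prenyl-bearing α'-methylene becomes C8, and its α- and β-carbons become C4a and C5, so the prenyl position is fixed before the ring exists.
- The enone comes from 6-methylhept-5-en-2-one (methyl-side lithium enolate) and 3-[4-(allyloxy)phenyl]propanal by aldol addition and dehydration. The aldehyde comes from methyl 3-(4-hydroxyphenyl)propanoate.
- Ring order: the carbocycle of ring A first (step 5), made aromatic by selenoxide elimination across C5–C6 (steps 6 and 7), then the pyran ring (step 8).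

Key step: step 5

Remarks on the chemistry: the target has no stereocentre and no double bond that needs a descriptor. The phenol is carried as an allyl ether because an aryl silyl ether is not expected to last in NaOMe/MeOH at reflux, whereas the allyl ether should, and it comes off at the end with zerovalent palladium without acid. LiN(iPr)2 is taken as the commercial solution.

**Route**

Step 1
Reactants: 1 methyl 3-(4-hydroxyphenyl)propanoate
Product: 2 methyl 3-[4-(allyloxy)phenyl]propanoate
Conditions: allyl bromide, K2CO3, acetone, reflux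
Reagents that add atoms: allyl bromide, C=CCBr
Why: Williamson etherification, in which the carbonate-generated phenoxide displaces bromide from the reactive allylic halide while the methyl ester is inert to K2CO3 in acetone.

Step 2
Reactants: 2 methyl 3-[4-(allyloxy)phenyl]propanoate
Product: 3 3-[4-(allyloxy)phenyl]propanal
Conditions: iBu2AlH (1.05 equiv), CH2Cl2, −78 °C; MeOH, then aqueous potassium sodium tartrate
Reagents that add atoms: none
Why: Partial ester reduction with iBu2AlH at −78 °C should stop at the aluminium hemiacetal, which releases the aldehyde only on work-up, and the allyl ether is inert.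

Step 3
Reactants: 4 6-methylhept-5-en-2-one; 3 3-[4-(allyloxy)phenyl]propanal
Product: 5 (±)-1-[4-(allyloxy)phenyl]-3-hydroxy-9-methyldec-8-en-5-one
Conditions: LiN(iPr)2 (lithium diisopropylamide, 1.1 equiv), THF, −78 °C, ketone 4 added to the base; then 3, −78 °C; aq. NH4Cl
Reagents that add atoms: none
Why: Directed aldol addition, in which kinetic deprotonation of the methyl ketone on its methyl side gives the less substituted lithium enolate, which adds to the aldehyde faster than it enolizes it; the new carbinol centre forms without control (racemic) and is removed in step 4.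

Step 4
Reactants: 5 (±)-1-[4-(allyloxy)phenyl]-3-hydroxy-9-methyldec-8-en-5-one
Product: 7 (E)-1-[4-(allyloxy)phenyl]-9-methyldeca-3,8-dien-5-one, via mesylate 6 (not isolated)
Conditions: MsCl, Et3N (3 equiv), CH2Cl2, 0 °C to rt
Reagents that add atoms: none
Why: Mesylation of the β-hydroxyl and E1cB elimination by Et3N should give the conjugated enone, for which the E geometry is the thermodynamically favoured outcome.

Step 5
Reactants: 7 (E)-1-[4-(allyloxy)phenyl]-9-methyldeca-3,8-dien-5-one; 8 dimethyl malonate
Product: 10 (±)-methyl trans-6-{2-[4-(allyloxy)phenyl]ethyl}-4-hydroxy-3-(3-methylbut-2-enyl)-2-oxocyclohex-3-ene-1-carboxylate (enol form), via malonate Michael adduct 9 (not isolated)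
Conditions: NaOMe (1.4 equiv), MeOH, rt then reflux; then cold aq. HCl to pH 3
Reagents that add atoms: none
Why: NaOMe generates sodiomalonate, which adds reversibly in 1,4-fashion to the β-carbon of enone 7 (C5–C6 bond) to give adduct 9, whose ketone then enolizes toward the prenyl-bearing methylene and attacks one malonate ester with loss of methoxide (C7–C8 bond). The closest known reaction is the classical Michael–Claisen annulation of alkylidene ketones with malonic esters to 4-alkoxycarbonylcyclohexane-1,3-diones, which is also used with ketones that close through a substituted methylene to give 2-alkyl diones. The one ring closed is the six-membered carbocycle that becomes ring A, in a 6-exo-trig Dieckmann-type closure, and the enolate on the former enone α-carbon could reach an ester only through a four-membered ring, so a single constitution should result. The C5 centre is set without control in the conjugate addition (racemic), and the C6 centre stays epimerizable between ketone and ester and should settle trans to the C5 side chain under the equilibrating base; both centres are erased on aromatization. The step needs 1,4- over 1,2-addition, which the soft stabilized malonate anion secures, and it needs the sequence to be pulled forward, which the irreversible deprotonation of the acidic dione product by methoxide secures. The allyl ether and the trisubstituted alkene are inert to NaOMe, and methyl esters in methanol rule out ester scrambling.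

Step 6
Reactants: 10 (±)-methyl trans-6-{2-[4-(allyloxy)phenyl]ethyl}-4-hydroxy-3-(3-methylbut-2-enyl)-2-oxocyclohex-3-ene-1-carboxylate
Product: 11 (±)-methyl 6-{2-[4-(allyloxy)phenyl]ethyl}-4-hydroxy-3-(3-methylbut-2-enyl)-2-oxo-1-(phenylselanyl)cyclohex-3-ene-1-carboxylate, selenium trans to the neighbouring side chain and cis to the neighbouring ring hydrogen
Conditions: LiN(iPr)2 (2.1 equiv), THF, −78 to 0 °C; PhSeCl (1.05 equiv), −78 °C; AcOH
Reagents that add atoms: benzeneselenenyl chloride, Cl[Se]c1ccccc1
Why: Two equivalents of amide base should give the dianion (dione enolate plus ester enolate at C6), whose last-formed and most nucleophilic carbon C6 is selenenylated as in the α-selenenylation of ester enolates, the electrophile entering anti to the C5 side chain and so cis to C5–H as the later syn-elimination requires; selenenylation at C4a instead would lead to the same arene.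

Step 7
Reactants: 11 (±)-methyl 6-{2-[4-(allyloxy)phenyl]ethyl}-4-hydroxy-3-(3-methylbut-2-enyl)-2-oxo-1-(phenylselanyl)cyclohex-3-ene-1-carboxylate
Product: 14 methyl 6-{2-[4-(allyloxy)phenyl]ethyl}-2,4-dihydroxy-3-(3-methylbut-2-enyl)benzoate, via selenoxide 12 (not isolated), via cyclohexadienone tautomer 13 (not isolated)
Conditions: 30% aq. H2O2 (3 equiv), pyridine, CH2Cl2, 0 °C to rt
Reagents that add atoms: none
Why: Selenide oxidation is much faster than epoxidation of the alkenes, the selenoxide undergoes syn-elimination with the cis C5–H at or below room temperature (selenoxide elimination), and the resulting cross-conjugated dienone should tautomerize at once to the aromatic resorcylate, with pyridine buffering the selenium acids.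

Step 8
Reactants: 14 methyl 6-{2-[4-(allyloxy)phenyl]ethyl}-2,4-dihydroxy-3-(3-methylbut-2-enyl)benzoate; 15 3-methylbut-2-enal
Product: 17 methyl 5-{2-[4-(allyloxy)phenyl]ethyl}-7-hydroxy-2,2-dimethyl-8-(3-methylbut-2-enyl)-2H-chromene-6-carboxylate, via ortho-quinone methide 16 (not isolated)
Conditions: 15 (2 equiv), ethylenediammonium diacetate (20 mol %), toluene, reflux
Reagents that add atoms: none
Why: Amine-salt-catalysed aldol-type condensation of the enal at C4a, the only unsubstituted ring carbon (ortho to the free C8a hydroxyl, para to the chelated C7 hydroxyl), followed by dehydration to the ortho-quinone methide and oxa-6π electrocyclization, is the standard chromene annulation of resorcinols, and only this one chromene can form because the chelated hydroxyl has no free ortho carbon.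

Step 9
Reactants: 17 methyl 5-{2-[4-(allyloxy)phenyl]ethyl}-7-hydroxy-2,2-dimethyl-8-(3-methylbut-2-enyl)-2H-chromene-6-carboxylate
Product: 18 methyl 7-hydroxy-5-[2-(4-hydroxyphenyl)ethyl]-2,2-dimethyl-8-(3-methylbut-2-enyl)-2H-chromene-6-carboxylate
Conditions: Pd(PPh3)4 (5 mol %, zerovalent palladium), morpholine (5 equiv), THF, rt to 40 °C
Reagents that add atoms: none
Why: Tsuji–Trost deallylation, in which zerovalent palladium ionizes the unhindered primary allyl aryl ether and morpholine captures the π-allyl complex, while the prenyl group has no leaving group and the tertiary ring-bound allylic ether of the chromene should ionize far more slowly.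

**Compound list**

1 | methyl 3-(4-hydroxyphenyl)propanoate | COC(=O)CCc1ccc(O)cc1 | starting material
2 | methyl 3-[4-(allyloxy)phenyl]propanoate | COC(=O)CCc1ccc(OCC=C)cc1 | intermediate
3 | 3-[4-(allyloxy)phenyl]propanal | O=CCCc1ccc(OCC=C)cc1 | intermediate
4 | 6-methylhept-5-en-2-one | CC(=O)CCC=C(C)C | starting material
5 | (±)-1-[4-(allyloxy)phenyl]-3-hydroxy-9-methyldec-8-en-5-one | CC(C)=CCCC(=O)CC(O)CCc1ccc(OCC=C)cc1 | intermediate
6 | (±)-1-[4-(allyloxy)phenyl]-9-methyl-5-oxodec-8-en-3-yl methanesulfonate | CC(C)=CCCC(=O)CC(OS(C)(=O)=O)CCc1ccc(OCC=C)cc1 | intermediate (not isolated)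
7 | (E)-1-[4-(allyloxy)phenyl]-9-methyldeca-3,8-dien-5-one | CC(C)=CCCC(=O)/C=C/CCc1ccc(OCC=C)cc1 | intermediate
8 | dimethyl malonate | COC(=O)CC(=O)OC | starting material
9 | (±)-dimethyl 2-{1-[4-(allyloxy)phenyl]-9-methyl-5-oxodec-8-en-3-yl}malonate | COC(=O)C(C(=O)OC)C(CCc1ccc(OCC=C)cc1)CC(=O)CCC=C(C)C | intermediate (not isolated)
10 | (±)-methyl trans-6-{2-[4-(allyloxy)phenyl]ethyl}-4-hydroxy-3-(3-methylbut-2-enyl)-2-oxocyclohex-3-ene-1-carboxylate (racemic, one enantiomer drawn, enol form) | COC(=O)[C@@H]1C(=O)C(CC=C(C)C)=C(O)C[C@H]1CCc1ccc(OCC=C)cc1 | intermediate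
11 | (±)-methyl 6-{2-[4-(allyloxy)phenyl]ethyl}-4-hydroxy-3-(3-methylbut-2-enyl)-2-oxo-1-(phenylselanyl)cyclohex-3-ene-1-carboxylate (racemic, one enantiomer drawn, Se cis to the neighbouring ring H) | COC(=O)[C@@]1([Se]c2ccccc2)C(=O)C(CC=C(C)C)=C(O)C[C@H]1CCc1ccc(OCC=C)cc1 | intermediate
12 | selenoxide of 11 (configuration at selenium not defined) | COC(=O)[C@@]1([Se](=O)c2ccccc2)C(=O)C(CC=C(C)C)=C(O)C[C@H]1CCc1ccc(OCC=C)cc1 | intermediate (not isolated)
13 | methyl 2-{2-[4-(allyloxy)phenyl]ethyl}-4-hydroxy-5-(3-methylbut-2-enyl)-6-oxocyclohexa-1,4-diene-1-carboxylate | COC(=O)C1=C(CCc2ccc(OCC=C)cc2)CC(O)=C(CC=C(C)C)C1=O | intermediate (not isolated)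
14 | methyl 6-{2-[4-(allyloxy)phenyl]ethyl}-2,4-dihydroxy-3-(3-methylbut-2-enyl)benzoate | COC(=O)c1c(O)c(CC=C(C)C)c(O)cc1CCc1ccc(OCC=C)cc1 | intermediate
15 | 3-methylbut-2-enal | CC(C)=CC=O | starting material
16 | methyl 2-{2-[4-(allyloxy)phenyl]ethyl}-6-hydroxy-3-(3-methylbut-2-enylidene)-5-(3-methylbut-2-enyl)-4-oxocyclohexa-1,5-diene-1-carboxylate (ortho-quinone methide) | COC(=O)C1=C(CCc2ccc(OCC=C)cc2)C(=CC=C(C)C)C(=O)C(CC=C(C)C)=C1O | intermediate (not isolated)
17 | methyl 5-{2-[4-(allyloxy)phenyl]ethyl}-7-hydroxy-2,2-dimethyl-8-(3-methylbut-2-enyl)-2H-chromene-6-carboxylate | COC(=O)c1c(O)c(CC=C(C)C)c2c(c1CCc1ccc(OCC=C)cc1)C=CC(C)(C)O2 | intermediate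
18 | methyl 7-hydroxy-5-[2-(4-hydroxyphenyl)ethyl]-2,2-dimethyl-8-(3-methylbut-2-enyl)-2H-chromene-6-carboxylate | COC(=O)c1c(O)c(CC=C(C)C)c2c(c1CCc1ccc(O)cc1)C=CC(C)(C)O2 | target

**Step count**

Total steps: 9. Longest linear sequence: 9 steps (1 to 18).

**Steps most likely to fail**

Step 5. The Claisen closure must pass through the enolate of the more substituted, prenyl-bearing methylene. If it lags, retro-Michael cleavage, base-induced deconjugation and self-condensation of the enone may take over and the sequence may stall at the open-chain adduct. The fallback moves the prenyl introduction behind the ring formation, so that the annulation runs through a methyl ketone, the best-precedented case. It sets out from aldehyde 3 and comes back at 10.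
- Wittig olefination of 3 with 1-(triphenylphosphoranylidene)propan-2-one (toluene, 80 °C) should give (E)-6-[4-(allyloxy)phenyl]hex-3-en-2-one F1.
- Dimethyl malonate 8 and NaOMe in refluxing MeOH should give, through (±)-dimethyl 2-{1-[4-(allyloxy)phenyl]-5-oxohexan-3-yl}malonate F2, (±)-methyl trans-6-{2-[4-(allyloxy)phenyl]ethyl}-4-hydroxy-2-oxocyclohex-3-ene-1-carboxylate F3.
- C-alkylation of the potassium enolate of F3 (KOH, 1.0 equiv, water/acetone, rt) with 1-bromo-3-methylbut-2-ene at the carbon between the two ring carbonyls should give 10. The O-alkylated enol ether is the expected by-product and would be separated.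

Step 6. The second deprotonation may be incomplete (poorly soluble dilithium salt), selenenylation may occur at the dione carbon C8 or on the face that leaves no syn hydrogen, or PhSeCl may add to the prenyl alkene. The fallback replaces the dianion and selenium by soft enolization and palladium dehydrogenation. It sets out from 10 and comes back at 14, so that steps 6 and 7 are bypassed.
- Me3SiOTf and Et3N (CH2Cl2, 0 °C) should give the bis(silyl) dienol ether (±)-methyl 6-{2-[4-(allyloxy)phenyl]ethyl}-3-(3-methylbut-2-enyl)-2,4-bis(trimethylsilyloxy)cyclohexa-1,3-diene-1-carboxylate F4.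
- Saegusa–Ito oxidation with Pd(OAc)2 (divalent palladium, 1.1 equiv, MeCN, rt) should remove hydrogen from C5 and C6 and give methyl 2-{2-[4-(allyloxy)phenyl]ethyl}-5-(3-methylbut-2-enyl)-6-oxo-4-(trimethylsilyloxy)cyclohexa-1,4-diene-1-carboxylate F5.
- Mild aqueous acid should hydrolyse F5 to dienone 13, which tautomerizes to 14.

Step 8. C–C bond formation at the crowded C4a (flanked by a hydroxyl and the arylethyl chain) on a benzoate-deactivated ring may be slow, so that self-condensation of the enal dominates. The fallback brings in the C2–C3–C4 unit through oxygen first. It sets out from 14 and comes back at 17.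
- O-alkylation of the non-chelated C8a hydroxyl with 3-chloro-3-methylbut-1-yne (DBU, CuCl2 catalytic, MeCN, 0 °C) should give methyl 6-{2-[4-(allyloxy)phenyl]ethyl}-2-hydroxy-3-(3-methylbut-2-enyl)-4-(2-methylbut-3-yn-2-yloxy)benzoate F6.
- Heating in xylene at 140 °C, below the onset of the allyl aryl ether rearrangement, should bring about the aromatic propargyl Claisen rearrangement to C4a, the only free ortho carbon. This gives (±)-methyl 2-{2-[4-(allyloxy)phenyl]ethyl}-6-hydroxy-3-(3-methylbuta-1,2-dienyl)-5-(3-methylbut-2-enyl)-4-oxocyclohexa-1,5-diene-1-carboxylate F7, which enolizes to methyl 2-{2-[4-(allyloxy)phenyl]ethyl}-4,6-dihydroxy-3-(3-methylbuta-1,2-dienyl)-5-(3-methylbut-2-enyl)benzoate F8.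
- A 1,5-hydrogen shift in F8 leads to the same ortho-quinone methide 16, and oxa-6π closure gives 17.

**Further compounds**

F1 | step 5 | (E)-6-[4-(allyloxy)phenyl]hex-3-en-2-one | CC(=O)/C=C/CCc1ccc(OCC=C)cc1
F2 | step 5 | (±)-dimethyl 2-{1-[4-(allyloxy)phenyl]-5-oxohexan-3-yl}malonate | COC(=O)C(C(=O)OC)C(CCc1ccc(OCC=C)cc1)CC(C)=O
F3 | step 5 | (±)-methyl trans-6-{2-[4-(allyloxy)phenyl]ethyl}-4-hydroxy-2-oxocyclohex-3-ene-1-carboxylate | COC(=O)[C@@H]1C(=O)C=C(O)C[C@H]1CCc1ccc(OCC=C)cc1
F4 | step 6 | (±)-methyl 6-{2-[4-(allyloxy)phenyl]ethyl}-3-(3-methylbut-2-enyl)-2,4-bis(trimethylsilyloxy)cyclohexa-1,3-diene-1-carboxylate | COC(=O)C1=C(O[Si](C)(C)C)C(CC=C(C)C)=C(O[Si](C)(C)C)CC1CCc1ccc(OCC=C)cc1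
F5 | step 6 | methyl 2-{2-[4-(allyloxy)phenyl]ethyl}-5-(3-methylbut-2-enyl)-6-oxo-4-(trimethylsilyloxy)cyclohexa-1,4-diene-1-carboxylate | COC(=O)C1=C(CCc2ccc(OCC=C)cc2)CC(O[Si](C)(C)C)=C(CC=C(C)C)C1=O
F6 | step 8 | methyl 6-{2-[4-(allyloxy)phenyl]ethyl}-2-hydroxy-3-(3-methylbut-2-enyl)-4-(2-methylbut-3-yn-2-yloxy)benzoate | COC(=O)c1c(O)c(CC=C(C)C)c(OC(C)(C)C#C)cc1CCc1ccc(OCC=C)cc1
F7 | step 8 | (±)-methyl 2-{2-[4-(allyloxy)phenyl]ethyl}-6-hydroxy-3-(3-methylbuta-1,2-dienyl)-5-(3-methylbut-2-enyl)-4-oxocyclohexa-1,5-diene-1-carboxylate | COC(=O)C1=C(CCc2ccc(OCC=C)cc2)C(C=C=C(C)C)C(=O)C(CC=C(C)C)=C1O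
F8 | step 8 | methyl 2-{2-[4-(allyloxy)phenyl]ethyl}-4,6-dihydroxy-3-(3-methylbuta-1,2-dienyl)-5-(3-methylbut-2-enyl)benzoate | COC(=O)c1c(O)c(CC=C(C)C)c(O)c(C=C=C(C)C)c1CCc1ccc(OCC=C)cc1
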